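**Conventions.** Iridoid numbering is used in the text: C1 (acetal), O2, C3=C4, C5 and C9 (ring fusion), C6, C7, C8, C10 (CH2 on C8), C11 (CH2 on C4). In cyclopenta[c]pyran locants these are C5 = 4a, C6 = 5, C7 = 6, C8 = 7, C9 = 7a. β is the face carrying H‑5 and H‑9. The target is (1S,5S,7S,8R,9S): 1β‑O‑isovaleroyl, 7β‑OAc, 8α‑OH, 8β‑CH2OH. Numbered compounds are substrates and carbon‑contributing partners; simple reagents appear under conditions.

**Assumption.** The isothiourea antipode that gives (S)‑4 in Step 2 is taken to be (S)‑benzotetramisole; if the sense is opposite, the commercial enantiomer is used.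

## Retrosynthetic overview

1. Cut the C4–C11 bond last: the target comes from a C4 enol triflate and an (isovaleroyloxy)methyl‑tin reagent (proposed new Stille‑type acyloxymethylation).
2. The 7β‑OAc / 8α‑OH / 10‑OH array comes from C7‑selective acetolysis of a 7α,8α‑epoxy alcohol, made by Sharpless epoxidation of the C7=C8 allylic alcohol.
3. The allylic alcohol and enol triflate come from a bicyclic keto ester (C4 ketone, C8 ester).
4. The cyclopentene ring is formed second, by a phosphine‑catalysed [3+2] of an allenoate onto a preformed pyranone.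
5. The pyranone comes from furfuryl alcohol (Achmatowicz), then a dynamic kinetic isovaleroylation that sets C1 and installs the C1 ester of the target.

## Route

**Step 1**
Reactants: 1, furfuryl alcohol
Product: 2, (±)-6-hydroxy-2H-pyran-3(6H)-one
Conditions: NBS, NaHCO3, NaOAc, THF/H2O (4:1), 0 °C
Reagents that add atoms: water, O
Why: Achmatowicz oxidative ring expansion gives the racemic lactol, whose acetal centre epimerises freely by ring–chain tautomerism (used in Step 2).

**Step 2**
Reactants: 2; 3, isovaleric anhydride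
Product: 4, (2S)-5-oxo-5,6-dihydro-2H-pyran-2-yl 3-methylbutanoate
Conditions: (S)-BTM (5 mol %), i-Pr2NEt, CHCl3, −20 → 0 °C
Reagents that add atoms: isovaleric anhydride, CC(C)CC(=O)OC(=O)CC(C)C
Why: Isothiourea‑catalysed dynamic kinetic asymmetric acylation of the rapidly racemising lactol sets the acetal carbon (future C1) as S and installs the C1 isovalerate that is kept to the end.

**Step 3**
Reactants: 5, tert-butyl (triphenylphosphoranylidene)acetate; 6, acetyl chloride
Product: 7, tert-butyl buta-2,3-dienoate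
Conditions: Et3N, CH2Cl2, 0 °C → rt
Reagents that add atoms: acetyl chloride, CC(=O)Cl (supplies the CH2=C unit via ketene)
Why: Wittig olefination of ketene generated in situ from acetyl chloride is the standard allenoate synthesis.

**Step 4**
Reactants: 4; 7
Product: 8, tert-butyl (1S,4aS,7aS)-1-[(3-methylbutanoyl)oxy]-4-oxo-1,3,4,4a,5,7a-hexahydrocyclopenta[c]pyran-7-carboxylate (cis‑fused; H‑5, H‑9 and 1‑O‑acyl all β; C7=C8 with the ester on C8)
Conditions: PPh3 (20 mol %), toluene, 80 °C
Reagents that add atoms: tert-butyl buta-2,3-dienoate, C=C=CC(=O)OC(C)(C)C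
Why: Lu phosphine‑catalysed allenoate–enone [3+2] annulation, in which the zwitterion α‑carbon adds to C9 anti to the pseudo‑axial C1 acyloxy group and ring closure at C5 is necessarily cis, setting 5S and 9S.

**Step 5**
Reactants: 8
Product: 9, tert-butyl (1S,4aS,7aS)-1-[(3-methylbutanoyl)oxy]-4-[(trifluoromethanesulfonyl)oxy]-1,4a,5,7a-tetrahydrocyclopenta[c]pyran-7-carboxylate (C3=C4 enol triflate)
Conditions: KHMDS, THF, −78 °C; then Comins' reagent, −78 °C
Reagents that add atoms: Comins' reagent, FC(F)(F)S(=O)(=O)N(c1ccc(Cl)cn1)S(=O)(=O)C(F)(F)F (supplies CF3SO2)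
Why: Kinetic enolisation at the accessible C3 methylene, not the hindered ring‑fusion C5–H, followed by O‑triflation; the ketone is far more acidic than either ester, and no stereocentre is affected.

**Step 6**
Reactants: 9
Product: 10, (1S,4aS,7aS)-1-[(3-methylbutanoyl)oxy]-4-[(trifluoromethanesulfonyl)oxy]-1,4a,5,7a-tetrahydrocyclopenta[c]pyran-7-carboxylic acid
Conditions: TFA/CH2Cl2 (1:4), 0 °C → rt
Reagents that add atoms: none
Why: Acidolysis of the tert‑butyl ester; the acyl acetal and vinyl triflate tolerate TFA because the electron‑poor enol triflate disfavours oxocarbenium formation at C1.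

**Step 7**
Reactants: 10
Product: 11, (1S,4aS,7aS)-7-(hydroxymethyl)-4-[(trifluoromethanesulfonyl)oxy]-1,4a,5,7a-tetrahydrocyclopenta[c]pyran-1-yl 3-methylbutanoate
Conditions: i-BuOCOCl, N-methylmorpholine, THF, −15 °C; then NaBH4, THF/H2O, −15 → 0 °C, 15 min
Reagents that add atoms: none
Why: Chemoselective reduction of the acid via its mixed carbonic anhydride gives the C10 allylic alcohol without touching the C1 isovalerate or the triflate, which a direct hydride reduction of an ester would not allow.

**Step 8**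
Reactants: 11
Product: 12, [(1S,4aS,6R,7R,7aS)-6,7-epoxy-7-(hydroxymethyl)-4-[(trifluoromethanesulfonyl)oxy]-1,4a,5,6,7,7a-hexahydrocyclopenta[c]pyran-1-yl] 3-methylbutanoate (7α,8α‑epoxide, O anti to H‑9; CH2OH on C8 β)
Conditions: Ti(OiPr)4 (1.1 equiv), D-(−)-diisopropyl tartrate (1.3 equiv), t-BuOOH, 4 Å MS, CH2Cl2, −20 °C; citric acid work‑up
Reagents that add atoms: tert-butyl hydroperoxide, CC(C)(C)OO (supplies O)
Why: Sharpless asymmetric epoxidation of the primary allylic alcohol, where the D‑tartrate ("2R" series) delivers oxygen to the α‑face under reagent control and sets C7 and C8 as R,R.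

**Step 9**
Reactants: 12; 13, acetic acid
Product: 14, (1S,4aS,6S,7R,7aS)-6-acetoxy-7-hydroxy-7-(hydroxymethyl)-4-[(trifluoromethanesulfonyl)oxy]-1,4a,5,6,7,7a-hexahydrocyclopenta[c]pyran-1-yl 3-methylbutanoate (7β‑OAc, 8α‑OH, 8β‑CH2OH)
Conditions: Ti(OiPr)4 (1.5 equiv), AcOH (2 equiv), CH2Cl2, 0 °C → rt; aqueous tartaric acid work‑up
Reagents that add atoms: acetic acid, CC(=O)O
Why: Ti(IV)‑mediated C3‑selective opening of a 2,3‑epoxy alcohol by carboxylate (Sharpless), where SN2 attack at secondary C7 from the β‑face inverts C7 to S while the C8–O bond is retained as the 8α‑OH.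

**Step 10**
Reactants: 15, (tributylstannyl)methanol; 16, isovaleryl chloride
Product: 17, (tributylstannyl)methyl 3-methylbutanoate
Conditions: pyridine, DMAP (cat.), CH2Cl2, 0 °C
Reagents that add atoms: isovaleryl chloride, CC(C)CC(=O)Cl
Why: Simple O‑acylation of a primary alcohol.

**Step 11**
Reactants: 14; 17
Product: 18, [(1S,4aS,6S,7R,7aS)-6-acetoxy-7-hydroxy-7-(hydroxymethyl)-1-[(3-methylbutanoyl)oxy]-1,4a,5,6,7,7a-hexahydrocyclopenta[c]pyran-4-yl]methyl 3-methylbutanoate
Conditions: Pd2(dba)3 (5 mol %), AsPh3 (20 mol %), CuCl (2 equiv), LiCl (4 equiv), DMSO, 45 °C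
Reagents that add atoms: (tributylstannyl)methyl 3-methylbutanoate, CCCC[Sn](CCCC)(CCCC)COC(=O)CC(C)C (supplies CH2OC(=O)CH2CH(CH3)2)
Why: Proposed new method: Pd/Cu‑co‑catalysed Stille‑type transfer of an intact acyloxymethyl group from tin to a cyclic β‑alkoxy enol triflate bearing free hydroxyls, forging the C4–C11 bond and delivering the second isovalerate in one step without touching a stereocentre; mechanistically, Pd(0) adds oxidatively to C4–OTf, the α‑oxygenated CH2 transmetalates Sn→Cu→Pd in preference to n‑butyl (α‑heteroatom activation assisted by C=O→Sn coordination), and reductive elimination gives a glycal‑type allylic ester that ionises only slowly with the weakly donating AsPh3/Pd(0); the neutral conditions avoid acetyl migration; the closest known reaction types are the Kosugi–Migita–Stille hydroxymethylation of vinyl triflates with Bu3SnCH2OH, Pd/Cu coupling of α‑acyloxyalkylstannanes with acid chlorides, and cross‑coupling of acyloxymethyl‑zinc or ‑trifluoroborate reagents with aryl halides.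

## Compound list

1 | furfuryl alcohol | OCc1ccco1 | starting material
2 | (±)-6-hydroxy-2H-pyran-3(6H)-one | O=C1COC(O)C=C1 | intermediate
3 | isovaleric anhydride | CC(C)CC(=O)OC(=O)CC(C)C | starting material
4 | (2S)-5-oxo-5,6-dihydro-2H-pyran-2-yl 3-methylbutanoate | O=C1CO[C@@H](OC(=O)CC(C)C)C=C1 | intermediate
5 | tert-butyl (triphenylphosphoranylidene)acetate | CC(C)(C)OC(=O)C=P(c1ccccc1)(c1ccccc1)c1ccccc1 | starting material
6 | acetyl chloride | CC(=O)Cl | starting material
7 | tert-butyl buta-2,3-dienoate | C=C=CC(=O)OC(C)(C)C | intermediate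
8 | tert-butyl (1S,4aS,7aS)-1-[(3-methylbutanoyl)oxy]-4-oxo-1,3,4,4a,5,7a-hexahydrocyclopenta[c]pyran-7-carboxylate | O=C1CO[C@@H](OC(=O)CC(C)C)[C@@H]2C(C(=O)OC(C)(C)C)=CC[C@H]12 | intermediate
9 | tert-butyl (1S,4aS,7aS)-1-[(3-methylbutanoyl)oxy]-4-(triflyloxy)-1,4a,5,7a-tetrahydrocyclopenta[c]pyran-7-carboxylate | O=S(=O)(OC1=CO[C@@H](OC(=O)CC(C)C)[C@@H]2C(C(=O)OC(C)(C)C)=CC[C@H]12)C(F)(F)F | intermediate
10 | (1S,4aS,7aS)-1-[(3-methylbutanoyl)oxy]-4-(triflyloxy)-1,4a,5,7a-tetrahydrocyclopenta[c]pyran-7-carboxylic acid | O=S(=O)(OC1=CO[C@@H](OC(=O)CC(C)C)[C@@H]2C(C(=O)O)=CC[C@H]12)C(F)(F)F | intermediate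
11 | (1S,4aS,7aS)-7-(hydroxymethyl)-4-(triflyloxy)-1,4a,5,7a-tetrahydrocyclopenta[c]pyran-1-yl 3-methylbutanoate | O=S(=O)(OC1=CO[C@@H](OC(=O)CC(C)C)[C@@H]2C(CO)=CC[C@H]12)C(F)(F)F | intermediate
12 | (1S,4aS,6R,7R,7aS)-6,7-epoxy-7-(hydroxymethyl)-4-(triflyloxy)-1,4a,5,6,7,7a-hexahydrocyclopenta[c]pyran-1-yl 3-methylbutanoate (α‑epoxide) | O=S(=O)(OC1=CO[C@@H](OC(=O)CC(C)C)[C@@H]2[C@]3(CO)O[C@@H]3C[C@H]12)C(F)(F)F | intermediate
13 | acetic acid | CC(=O)O | starting material
14 | (1S,4aS,6S,7R,7aS)-6-acetoxy-7-hydroxy-7-(hydroxymethyl)-4-(triflyloxy)-1,4a,5,6,7,7a-hexahydrocyclopenta[c]pyran-1-yl 3-methylbutanoate | O=S(=O)(OC1=CO[C@@H](OC(=O)CC(C)C)[C@@H]2[C@@](O)(CO)[C@@H](OC(C)=O)C[C@H]12)C(F)(F)F | intermediate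
15 | (tributylstannyl)methanol | CCCC[Sn](CCCC)(CCCC)CO | starting material
16 | isovaleryl chloride | CC(C)CC(=O)Cl | starting material
17 | (tributylstannyl)methyl 3-methylbutanoate | CCCC[Sn](CCCC)(CCCC)COC(=O)CC(C)C | intermediate
18 | [(1S,4aS,6S,7R,7aS)-6-acetoxy-7-hydroxy-7-(hydroxymethyl)-1-[(3-methylbutanoyl)oxy]-1,4a,5,6,7,7a-hexahydrocyclopenta[c]pyran-4-yl]methyl 3-methylbutanoate | CC(=O)O[C@H]1C[C@@H]2C(COC(=O)CC(C)C)=CO[C@@H](OC(=O)CC(C)C)[C@@H]2[C@@]1(O)CO | target

## Step count and risks

Total steps: 11. Longest linear sequence: 9 (Steps 1, 2, 4, 5, 6, 7, 8, 9, 11, from furfuryl alcohol); Steps 3 and 10 are one‑step reagent preparations.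

Three steps most likely to fail:

1. **Step 11 (proposed new acyloxymethyl Stille coupling).** Risks are slow sp3 transfer, competing butyl transfer, and Pd‑ionisation of the product's allylic ester. Fallback with known chemistry: TES‑protect the 10‑OH of 14; perform a Kosugi–Migita–Stille hydroxymethylation with 15 (Pd(PPh3)4, LiCl, dioxane, 90 °C) to give the C11 alcohol; acylate with 16/pyridine; remove TES with HF·pyridine.

2. **Step 8 (Sharpless epoxidation onto the presumably more hindered α‑face, possibly mismatched with substrate bias).** Fallback: abandon the α‑epoxide and use the substrate's own β‑preference. Protect the 10‑OH of 11 as its TBDPS ether; epoxidise with m‑CPBA on the convex β‑face; open the epoxide by acid‑catalysed hydrolysis at tertiary C8 with inversion to give the 7β,8α‑diol; acetylate the secondary 7‑OH; continue to the coupling and desilylate last with HF·pyridine.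

3. **Step 5 (C3 versus C5 regioselectivity of enolisation).** Fallback: replace kinetic enolate trapping with a thermodynamic enol‑silane relay. Form the O2‑conjugated Δ3 silyl enol ether under equilibrating soft enolisation (TMSOTf/Et3N), then exchange Si for Tf regiospecifically with CsF/PhNTf2 (one extra step).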